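**Plan**

Numbering: naphthalene C1 carries the aryl group, C2 and C3 the methyls, C4 is CH; ring A is C4a/C5–C8/C8a (OH on C6, OMe on C7), ring B is C1–C4/C4a/C8a, ring C is the 3,4,5-trimethoxyphenyl group.
Retrosynthesis: after the O–benzyl bond, the first cut is C2–C3, the bond between the two methyl-bearing carbons of ring B. This is possible because C3–C4 can be a propynyl group on C4a and C1=C2 a propenyl group on C8a of ring A, so alkene carbon C2 faces alkyne carbon C3.
Further cuts: C1=C2 (Wittig ethylidenation of a diaryl ketone), C1–ring C (aryl Grignard addition to an aldehyde) and C4–C4a (Sonogashira coupling), back to O-benzylvanillin.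
Forward: ring A (O-benzylvanillin) is brominated at the future C4a and propynylated, ring C is attached at the aldehyde carbon (future C1) and the ketone is ethylidenated. Ring B, the only ring made, is closed last by PtCl2-catalysed 6-endo cycloisomerization, and debenzylation ends the route.
Stereochemistry: the target has no stereocentre; the carbinol centre of 7 is racemic and is removed by oxidation, and the geometry of alkene 11 does not matter.

Key step: step 6

Remark: 1 is bought as such (the commercial benzyl ether of vanillin); alkene 11 is expected as an unseparated E/Z mixture (Z isomer: COc1cc(/C(=C\C)c2cc(OC)c(OC)c(OC)c2)c(C#CC)cc1OCc1ccccc1), drawn as E because both isomers should give 12.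

**Route**

Step 1
Reactants: 1 4-benzyloxy-3-methoxybenzaldehyde (O-benzylvanillin)
Product: 2 4-benzyloxy-2-bromo-5-methoxybenzaldehyde
Conditions: Br2, NaOAc, AcOH, rt
Reagents that add atoms: bromine, BrBr
Why: Electrophilic aromatic bromination, directed para to the methoxy group (ortho to the formyl group) because the benzyloxy oxygen is deactivated by conjugation with the para aldehyde, as in the bromination of veratraldehyde.

Step 2
Reactants: 2 4-benzyloxy-2-bromo-5-methoxybenzaldehyde; 3 propyne
Product: 4 4-benzyloxy-5-methoxy-2-(prop-1-yn-1-yl)benzaldehyde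
Conditions: propyne (solution in THF, excess), PdCl2(PPh3)2 (cat.), CuI (cat.), Et3N, THF, sealed vessel, 50 °C
Reagents that add atoms: propyne (3), CC#C
Why: Sonogashira coupling, in which the ortho formyl group speeds oxidative addition of zerovalent palladium into the otherwise electron-rich C–Br bond and is itself inert to the copper acetylide.

Step 3
Reactants: 4 4-benzyloxy-5-methoxy-2-(prop-1-yn-1-yl)benzaldehyde; 5 5-bromo-1,2,3-trimethoxybenzene
Product: 7 rac-[4-benzyloxy-5-methoxy-2-(prop-1-yn-1-yl)phenyl](3,4,5-trimethoxyphenyl)methanol, via 3,4,5-trimethoxyphenylmagnesium bromide 6 (not isolated)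
Conditions: 5, Mg turnings, THF, reflux; then 4, THF, −20 → 0 °C; aqueous work-up
Reagents that add atoms: 5-bromo-1,2,3-trimethoxybenzene (5), COc1cc(Br)cc(OC)c1OC
Why: Grignard formation followed by 1,2-addition to the aromatic aldehyde, which is fast at low temperature and leaves the internal alkyne untouched; the new carbinol centre is formed racemic and is erased by the oxidation in step 4.

Step 4
Reactants: 7 rac-[4-benzyloxy-5-methoxy-2-(prop-1-yn-1-yl)phenyl](3,4,5-trimethoxyphenyl)methanol
Product: 8 [4-benzyloxy-5-methoxy-2-(prop-1-yn-1-yl)phenyl](3,4,5-trimethoxyphenyl)methanone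
Conditions: Dess–Martin periodinane, CH2Cl2, rt
Reagents that add atoms: none
Why: Dess–Martin oxidation of a doubly benzylic secondary alcohol, which proceeds under near-neutral conditions that spare the alkyne, the benzyl ether and the electron-rich rings.

Step 5
Reactants: 8 [4-benzyloxy-5-methoxy-2-(prop-1-yn-1-yl)phenyl](3,4,5-trimethoxyphenyl)methanone; 9 ethyltriphenylphosphonium bromide
Product: 11 1-benzyloxy-2-methoxy-5-(prop-1-yn-1-yl)-4-[1-(3,4,5-trimethoxyphenyl)prop-1-en-1-yl]benzene (E/Z mixture), via ethylidenetriphenylphosphorane 10 (not isolated)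
Conditions: 9, KOtBu, THF, 0 °C → rt; then 8, THF, reflux
Reagents that add atoms: ethyltriphenylphosphonium bromide (9), CC[P+](c1ccccc1)(c1ccccc1)c1ccccc1.[Br-]
Why: Wittig olefination with a non-stabilised ylide, a reaction type that ethylidenates non-enolisable diaryl ketones on heating; no control of alkene geometry is needed because C2 is the reacting carbon in step 6 whichever isomer is formed.

Step 6
Reactants: 11 1-benzyloxy-2-methoxy-5-(prop-1-yn-1-yl)-4-[1-(3,4,5-trimethoxyphenyl)prop-1-en-1-yl]benzene (E/Z mixture)
Product: 12 6-benzyloxy-7-methoxy-2,3-dimethyl-1-(3,4,5-trimethoxyphenyl)naphthalene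
Conditions: PtCl2 (10 mol%), toluene, 80 °C, argon
Reagents that add atoms: none
Why: PtCl2 binds the propynyl triple bond as a π-acid, the propenyl carbon C2 adds to the methyl-bearing alkyne carbon C3, the resulting C1 cation (stabilised by ring C and by ring A, whose benzyloxy oxygen sits para to C8a) loses the C2 proton, and protonolysis of the C4–Pt bond releases the naphthalene and the catalyst. The closest known reaction type is the PtCl2-, AuCl3- or InCl3-catalysed cycloisomerization of ortho-alkynyl styrenes and ortho-alkynyl biaryls to naphthalenes and phenanthrenes. Ring B closes in the 6-endo-dig mode, and C2–C3 is the only new skeletal bond. No stereocentre is created, and since C2 is the attacking atom both alkene isomers of 11 should give the same product. The selectivity needed is 6-endo attack at C3 over 5-exo-dig attack at C4; it is favoured by the doubly aryl-stabilised cation at C1, the alkyl (not acyl or halogen) terminus of the alkyne, the strain of the alternative alkylidene-indene and the aromatic stabilisation gained on proton loss.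

Step 7
Reactants: 12 6-benzyloxy-7-methoxy-2,3-dimethyl-1-(3,4,5-trimethoxyphenyl)naphthalene
Product: 13 7-methoxy-2,3-dimethyl-1-(3,4,5-trimethoxyphenyl)naphthalen-6-ol (target CNP0280611.0)
Conditions: H2 (1 atm), Pd/C (10% palladium on carbon), EtOAc–MeOH, rt
Reagents that add atoms: none
Why: Hydrogenolysis of a benzyl aryl ether over Pd/C, to which the naphthalene core, the aryl methyl ethers and the biaryl bond are inert under one atmosphere of hydrogen at room temperature.

**Compound list**

1 | 4-benzyloxy-3-methoxybenzaldehyde (O-benzylvanillin) | COc1cc(C=O)ccc1OCc1ccccc1 | starting material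
2 | 4-benzyloxy-2-bromo-5-methoxybenzaldehyde | COc1cc(C=O)c(Br)cc1OCc1ccccc1 | intermediate
3 | propyne | CC#C | starting material
4 | 4-benzyloxy-5-methoxy-2-(prop-1-yn-1-yl)benzaldehyde | COc1cc(C=O)c(C#CC)cc1OCc1ccccc1 | intermediate
5 | 5-bromo-1,2,3-trimethoxybenzene | COc1cc(Br)cc(OC)c1OC | starting material
6 | 3,4,5-trimethoxyphenylmagnesium bromide (not isolated) | COc1cc([Mg]Br)cc(OC)c1OC | intermediate
7 | rac-[4-benzyloxy-5-methoxy-2-(prop-1-yn-1-yl)phenyl](3,4,5-trimethoxyphenyl)methanol | COc1cc(C(O)c2cc(OC)c(OC)c(OC)c2)c(C#CC)cc1OCc1ccccc1 | intermediate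
8 | [4-benzyloxy-5-methoxy-2-(prop-1-yn-1-yl)phenyl](3,4,5-trimethoxyphenyl)methanone | COc1cc(C(=O)c2cc(OC)c(OC)c(OC)c2)c(C#CC)cc1OCc1ccccc1 | intermediate
9 | ethyltriphenylphosphonium bromide | CC[P+](c1ccccc1)(c1ccccc1)c1ccccc1.[Br-] | starting material
10 | ethylidenetriphenylphosphorane (not isolated) | CC=P(c1ccccc1)(c1ccccc1)c1ccccc1 | intermediate
11 | 1-benzyloxy-2-methoxy-5-(prop-1-yn-1-yl)-4-[1-(3,4,5-trimethoxyphenyl)prop-1-en-1-yl]benzene, E/Z mixture (E isomer drawn) | COc1cc(/C(=C/C)c2cc(OC)c(OC)c(OC)c2)c(C#CC)cc1OCc1ccccc1 | intermediate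
12 | 6-benzyloxy-7-methoxy-2,3-dimethyl-1-(3,4,5-trimethoxyphenyl)naphthalene | COc1cc2c(-c3cc(OC)c(OC)c(OC)c3)c(C)c(C)cc2cc1OCc1ccccc1 | intermediate
13 | 7-methoxy-2,3-dimethyl-1-(3,4,5-trimethoxyphenyl)naphthalen-6-ol (systematic: 3-methoxy-6,7-dimethyl-5-(3,4,5-trimethoxyphenyl)naphthalen-2-ol) | COc1cc2c(-c3cc(OC)c(OC)c(OC)c3)c(C)c(C)cc2cc1O | target

**Step count and risks**

Total step count: 7. Longest linear sequence: 7 steps (1 → 13).

Steps most likely to fail:

Step 6. Attack of C2 on the ring-bound alkyne carbon C4 (5-exo-dig), encouraged by the C7 methoxy group para to the alkyne, could compete with the six-membered closure. Turnover could also stall if the electron-rich arenes or the congested vinyl–platinum intermediate hold the metal. Fallback: from 11, iodonium-induced carbocyclization (I2, NaHCO3, MeCN, rt) uses a stoichiometric electrophile in place of a π-acid catalyst; six-membered closure onto aryl alkynes is established for this reaction type. It should form the same C2–C3 bond and leave iodine on C4, giving 6-benzyloxy-4-iodo-7-methoxy-2,3-dimethyl-1-(3,4,5-trimethoxyphenyl)naphthalene F1. Hydrogenation of F1 over Pd/C in the presence of Et3N should then remove the C4 iodine and the benzyl group together, so the sequence rejoins the route at 13.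

Step 5. Addition of the ylide to the hindered, electron-rich diaryl ketone with its ortho substituent may be slow or incomplete. Fallback: from 8, addition of ethylmagnesium bromide (THF, 0 °C) should give rac-1-[4-benzyloxy-5-methoxy-2-(prop-1-yn-1-yl)phenyl]-1-(3,4,5-trimethoxyphenyl)propan-1-ol F2. Dehydration with catalytic p-TsOH in toluene, which passes through the readily formed doubly benzylic cation, should give 11, where the route is rejoined.

Step 2. Oxidative addition into the electron-rich aryl bromide may be slow while the volatile alkyne escapes or is consumed by copper-mediated oxidative dimerization. Fallback: from 2, Stille coupling with the liquid, preformed tributyl(prop-1-yn-1-yl)stannane (Pd(PPh3)4, toluene, 100 °C) should deliver 4 directly, without copper or a gaseous partner. No new compound arises and the route is rejoined at 4.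

Further compounds
F1 | step 6 | 6-benzyloxy-4-iodo-7-methoxy-2,3-dimethyl-1-(3,4,5-trimethoxyphenyl)naphthalene | COc1cc2c(-c3cc(OC)c(OC)c(OC)c3)c(C)c(C)c(I)c2cc1OCc1ccccc1
F2 | step 5 | rac-1-[4-benzyloxy-5-methoxy-2-(prop-1-yn-1-yl)phenyl]-1-(3,4,5-trimethoxyphenyl)propan-1-ol | CCC(O)(c1cc(OC)c(OC)c(OC)c1)c1cc(OC)c(OCc2ccccc2)cc1C#CC
F0 | step 2 | none | none
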